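Ring B is built, not bought. Its C1'(carbon)–C2'(OAr)–C3'(O)–C4'(O) array, with C5' and C6' as CH, is cut into methyl propiolate and a 1-aryloxy-2-methoxy-3-silyloxycyclohexa-1,3-diene. The crowded ether bond between ring A C3 and ring B C2' is made beforehand by addition–elimination on a bromo enone from cyclohexane-1,2-dione. One heating operation (Diels–Alder, then ethylene loss; Alder–Rickert) forms C1'–C2' and C5'–C6', closes ring B as an arene and fixes four contiguous substituents. C5' is then brominated ortho to the only free phenol. The precursor is the kinetic silyl dienol ether of a 3-aryloxy-2-methoxycyclohex-2-enone carrying the fully substituted ring A benzoate.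

Key step: step 9

Remark on the chemistry: ring A is numbered from its hydroxymethyl carbon (C1; ether oxygen on C3) and ring B likewise (C1'; ether oxygen on C2'). Adduct 13 is racemic and its two bridgehead stereocentres vanish on cycloreversion. 2-Fluoro-3,4-dimethoxybenzaldehyde, used only in a fallback, is assumed to be purchasable.

Step 1
Reactants: 1 2-bromo-3-hydroxy-4-methoxybenzaldehyde (2-bromoisovanillin)
Product: 2 2-bromo-3-formyl-6-methoxyphenyl acetate
Conditions: Ac2O, pyridine, DMAP (cat.), CH2Cl2, 0 °C to rt
Reagents that add atoms: acetic anhydride, CC(=O)OC(C)=O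
Why: DMAP-catalysed O-acylation of the phenol; as an acetate the C3 oxygen is a weak donor, so the C4 methoxy group should govern the next aromatic substitution.

Step 2
Reactants: 2 2-bromo-3-formyl-6-methoxyphenyl acetate
Product: 3 2,5-dibromo-3-formyl-6-methoxyphenyl acetate
Conditions: Br2, NaOAc, AcOH, 50 °C
Reagents that add atoms: bromine, BrBr
Why: Electrophilic aromatic bromination should go to C5, which is ortho to the methoxy group, para to the C2 bromine and meta to the formyl group, whereas C6 is ortho to the formyl group and only para to the acetoxy group; NaOAc buffers HBr so the acetate stays on.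

Step 3
Reactants: 3 2,5-dibromo-3-formyl-6-methoxyphenyl acetate
Product: 4 3-acetoxy-2,5-dibromo-4-methoxybenzoic acid
Conditions: NaClO2, NaH2PO4, 2-methyl-2-butene, t-BuOH/H2O, rt
Reagents that add atoms: sodium chlorite NaClO2, [Na+].[O-]Cl=O
Why: Pinnick oxidation converts the aryl aldehyde into the acid at about pH 4, leaving the aryl acetate and the bromides alone, while the alkene scavenges the hypochlorous acid that would otherwise chlorinate the ring.

Step 4
Reactants: 4 3-acetoxy-2,5-dibromo-4-methoxybenzoic acid
Product: 5 methyl 2,5-dibromo-3-hydroxy-4-methoxybenzoate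
Conditions: MeOH, H2SO4 (cat.), reflux
Reagents that add atoms: methanol, CO
Why: Fischer esterification of an acid with only one ortho substituent, with concurrent acid-catalysed methanolysis of the aryl acetate, should release the C3 phenol in the same operation.

Step 5
Reactants: 6 cyclohexane-1,2-dione
Product: 7 3-bromo-2-hydroxycyclohex-2-en-1-one (enol form of 3-bromocyclohexane-1,2-dione)
Conditions: Br2 (1.0 equiv), CH2Cl2, 0 °C
Reagents that add atoms: bromine, BrBr
Why: Electrophilic α-bromination of the enolised 1,2-dione at its enol carbon, followed by re-enolisation toward the brominated carbon, should give the bromo diosphenol.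

Step 6
Reactants: 7 3-bromo-2-hydroxycyclohex-2-en-1-one
Product: 8 3-bromo-2-methoxycyclohex-2-en-1-one
Conditions: Me2SO4, K2CO3, acetone, reflux
Reagents that add atoms: dimethyl sulfate, COS(=O)(=O)OC
Why: Williamson-type O-methylation of the acidic enol with a hard methylating agent; the only carbon terminus of the ambident anion is the fully substituted C–Br carbon, so C-alkylation should not compete.

Step 7
Reactants: 5 methyl 2,5-dibromo-3-hydroxy-4-methoxybenzoate; 8 3-bromo-2-methoxycyclohex-2-en-1-one
Product: 9 methyl 2,5-dibromo-4-methoxy-3-[(2-methoxy-3-oxocyclohex-1-en-1-yl)oxy]benzoate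
Conditions: Cs2CO3, DMF, 60 °C
Reagents that add atoms: none
Why: Conjugate addition–elimination (vinylogous acyl substitution) of the phenoxide at the β-carbon of the β-bromo enone makes the hindered C3–O bond on a non-aromatic sp2 carbon; because the enol oxygen is already methylated, base cannot deactivate the electrophile by deprotonation.

Step 8
Reactants: 9 methyl 2,5-dibromo-4-methoxy-3-[(2-methoxy-3-oxocyclohex-1-en-1-yl)oxy]benzoate
Product: 11 methyl 2,5-dibromo-3-{[3-(tert-butyldimethylsilyloxy)-2-methoxycyclohexa-1,3-dien-1-yl]oxy}-4-methoxybenzoate, via lithium dienolate 10 (not isolated)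
Conditions: LiN(i-Pr)2 (1.05 equiv), THF, −78 °C (9 added to the base); then TBSCl, DMPU, −78 °C to 0 °C
Reagents that add atoms: tert-butyldimethylsilyl chloride, CC(C)(C)[Si](C)(C)Cl
Why: Kinetic α'-deprotonation of a vinylogous ester by a hindered amide base (Stork–Danheiser regiochemistry) gives the cross-conjugated enolate, and O-silylation traps it as the 2-silyloxy diene; at −78 °C the γ-protons, the aryl ester and the aryl bromides should be left alone.

Step 9
Reactants: 11 methyl 2,5-dibromo-3-{[3-(tert-butyldimethylsilyloxy)-2-methoxycyclohexa-1,3-dien-1-yl]oxy}-4-methoxybenzoate; 12 methyl propiolate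
Product: 14 methyl 2,5-dibromo-3-[3-(tert-butyldimethylsilyloxy)-2-methoxy-6-(methoxycarbonyl)phenoxy]-4-methoxybenzoate, via bicyclo[2.2.2]octadiene adduct 13 (not isolated)
Conditions: 12 (5 equiv), BHT (cat.), o-xylene, sealed tube, 110 °C then 170 °C
Reagents that add atoms: none
Why: The electron-rich cisoid diene of 11 should add thermally to the alkyne of 12 in a concerted, asynchronous Diels–Alder reaction to give the bicyclo[2.2.2]octa-2,5-diene 13, which at the higher temperature loses its saturated two-carbon bridge as ethylene by retro-Diels–Alder reaction; this is the Alder–Rickert reaction, well established for 2-silyloxycyclohexa-1,3-dienes and acetylenic esters. Ring B, made of the four diene carbons and the two alkyne carbons, is closed by intermolecular [4+2] cycloaddition (forming C1'–C2' and C5'–C6') and becomes aromatic by cycloreversion. The two bridgehead stereocentres of 13 are transient and are erased on aromatisation, so no stereocontrol is needed. The selectivity required is regiochemical: the aryloxy group on the diene terminus and the silyloxy group next to the other terminus both enlarge the HOMO coefficient at the unsubstituted CH terminus, which pairs with the unsubstituted β-carbon of the propiolate, so the ester carbon bonds to the aryloxy-bearing terminus; the single internal methoxy donor, twisted between two substituents, opposes this but should be outweighed. Because the aryloxy carbon is a bridgehead in 13, the phenol cannot be expelled and ethylene loss is the only path to the arene. Staging the temperature should let the cycloaddition outrun [1,5]-hydrogen shifts of the diene.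

Step 10
Reactants: 14 methyl 2,5-dibromo-3-[3-(tert-butyldimethylsilyloxy)-2-methoxy-6-(methoxycarbonyl)phenoxy]-4-methoxybenzoate
Product: 15 methyl 2,5-dibromo-3-[3-hydroxy-2-methoxy-6-(methoxycarbonyl)phenoxy]-4-methoxybenzoate
Conditions: Bu4NF (1.1 equiv), AcOH (1.1 equiv), THF, 0 °C
Reagents that add atoms: none
Why: Fluoride-mediated cleavage of the aryl silyl ether frees the C4' phenol; the acetic acid buffer keeps the phenoxide and fluoride from attacking the two methyl esters.

Step 11
Reactants: 15 methyl 2,5-dibromo-3-[3-hydroxy-2-methoxy-6-(methoxycarbonyl)phenoxy]-4-methoxybenzoate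
Product: 16 methyl 2,5-dibromo-3-[4-bromo-3-hydroxy-2-methoxy-6-(methoxycarbonyl)phenoxy]-4-methoxybenzoate
Conditions: NBS (1.05 equiv), MeCN, 0 °C
Reagents that add atoms: N-bromosuccinimide, O=C1CCC(=O)N1Br
Why: Electrophilic bromination ortho to the only free phenol should go to C5', since the other ortho site carries the methoxy group and the para site the ester (as in the bromination of vanillate esters), while ring A is deactivated by its ester and two bromines.

Step 12
Reactants: 16 methyl 2,5-dibromo-3-[4-bromo-3-hydroxy-2-methoxy-6-(methoxycarbonyl)phenoxy]-4-methoxybenzoate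
Product: 17 methyl 2,5-dibromo-3-[4-bromo-2,3-dihydroxy-6-(methoxycarbonyl)phenoxy]-4-hydroxybenzoate
Conditions: BBr3 (6 equiv), CH2Cl2, −78 °C to 0 °C; then H2O
Reagents that add atoms: none
Why: Lewis acid-mediated cleavage of the two flanked aryl methyl ethers, which methyl benzoates and the diaryl ether should survive at or below 0 °C; doing this before the reduction keeps BBr3 away from benzylic alcohols, which it would convert into bromides.

Step 13
Reactants: 17 methyl 2,5-dibromo-3-[4-bromo-2,3-dihydroxy-6-(methoxycarbonyl)phenoxy]-4-hydroxybenzoate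
Product: 18 6-bromo-3-[2,5-dibromo-6-hydroxy-3-(hydroxymethyl)phenoxy]-4-(hydroxymethyl)benzene-1,2-diol (CNP0104332.0)
Conditions: i-Bu2AlH (10 equiv), THF, −78 °C to rt; then 1 M HCl
Reagents that add atoms: none
Why: Hydride reduction of both aryl methyl esters to benzylic alcohols; the three phenols are first converted into aluminium phenoxides (hence the excess), aryl bromides are inert to this reagent, and the cold acidic work-up releases the product without exposing the catechol to base.

Compound list
1 | 2-bromo-3-hydroxy-4-methoxybenzaldehyde (2-bromoisovanillin) | COc1ccc(C=O)c(Br)c1O | starting material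
2 | 2-bromo-3-formyl-6-methoxyphenyl acetate | COc1ccc(C=O)c(Br)c1OC(C)=O | intermediate
3 | 2,5-dibromo-3-formyl-6-methoxyphenyl acetate | COc1c(Br)cc(C=O)c(Br)c1OC(C)=O | intermediate
4 | 3-acetoxy-2,5-dibromo-4-methoxybenzoic acid | COc1c(Br)cc(C(=O)O)c(Br)c1OC(C)=O | intermediate
5 | methyl 2,5-dibromo-3-hydroxy-4-methoxybenzoate | COC(=O)c1cc(Br)c(OC)c(O)c1Br | intermediate
6 | cyclohexane-1,2-dione | O=C1CCCCC1=O | starting material
7 | 3-bromo-2-hydroxycyclohex-2-en-1-one | O=C1CCCC(Br)=C1O | intermediate
8 | 3-bromo-2-methoxycyclohex-2-en-1-one | COC1=C(Br)CCCC1=O | intermediate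
9 | methyl 2,5-dibromo-4-methoxy-3-[(2-methoxy-3-oxocyclohex-1-en-1-yl)oxy]benzoate | COC(=O)c1cc(Br)c(OC)c(OC2=C(OC)C(=O)CCC2)c1Br | intermediate
10 | cross-conjugated lithium dienolate of 9 (lithium on the former carbonyl oxygen, new C=C toward the former C6) | [Li+].[O-]C1=CCCC(Oc2c(Br)c(C(=O)OC)cc(Br)c2OC)=C1OC | intermediate
11 | methyl 2,5-dibromo-3-{[3-(tert-butyldimethylsilyloxy)-2-methoxycyclohexa-1,3-dien-1-yl]oxy}-4-methoxybenzoate | COC1=C(Oc2c(Br)c(C(=O)OC)cc(Br)c2OC)CCC=C1O[Si](C)(C)C(C)(C)C | intermediate
12 | methyl propiolate | C#CC(=O)OC | starting material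
13 | methyl 2,5-dibromo-3-{[5-(tert-butyldimethylsilyloxy)-6-methoxy-2-(methoxycarbonyl)bicyclo[2.2.2]octa-2,5-dien-1-yl]oxy}-4-methoxybenzoate (racemic) | COC(=O)C1=CC2CCC1(Oc1c(Br)c(C(=O)OC)cc(Br)c1OC)C(OC)=C2O[Si](C)(C)C(C)(C)C | intermediate
14 | methyl 2,5-dibromo-3-[3-(tert-butyldimethylsilyloxy)-2-methoxy-6-(methoxycarbonyl)phenoxy]-4-methoxybenzoate | COC(=O)c1ccc(O[Si](C)(C)C(C)(C)C)c(OC)c1Oc1c(Br)c(C(=O)OC)cc(Br)c1OC | intermediate
15 | methyl 2,5-dibromo-3-[3-hydroxy-2-methoxy-6-(methoxycarbonyl)phenoxy]-4-methoxybenzoate | COC(=O)c1ccc(O)c(OC)c1Oc1c(Br)c(C(=O)OC)cc(Br)c1OC | intermediate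
16 | methyl 2,5-dibromo-3-[4-bromo-3-hydroxy-2-methoxy-6-(methoxycarbonyl)phenoxy]-4-methoxybenzoate | COC(=O)c1cc(Br)c(O)c(OC)c1Oc1c(Br)c(C(=O)OC)cc(Br)c1OC | intermediate
17 | methyl 2,5-dibromo-3-[4-bromo-2,3-dihydroxy-6-(methoxycarbonyl)phenoxy]-4-hydroxybenzoate | COC(=O)c1cc(Br)c(O)c(O)c1Oc1c(Br)c(C(=O)OC)cc(Br)c1O | intermediate
18 | 6-bromo-3-[2,5-dibromo-6-hydroxy-3-(hydroxymethyl)phenoxy]-4-(hydroxymethyl)benzene-1,2-diol (CNP0104332.0) | OCc1cc(Br)c(O)c(Oc2c(CO)cc(Br)c(O)c2O)c1Br | target

Total step count: 13.
Longest linear sequence: 11 steps (steps 1–4 and 7–13, from 2-bromoisovanillin); the dione branch (steps 5 and 6) joins at step 7.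

Steps most likely to fail

Step 9. The cycloaddition may lose regiocontrol (the internal methoxy donor steering the ester to the other terminus), or the diene may undergo [1,5]-hydrogen migration and then expel the ring A phenol before it is intercepted. The fallback drops the ring construction and makes the diaryl ether by nucleophilic aromatic substitution; it sets out from 5 and comes back to the route at 18. The phenoxide of 5 (K2CO3, DMF, 110 °C) should displace fluoride from 2-fluoro-3,4-dimethoxybenzaldehyde (COc1ccc(C=O)c(F)c1OC), activated by its ortho formyl group, to give methyl 2,5-dibromo-3-(6-formyl-2,3-dimethoxyphenoxy)-4-methoxybenzoate F1. NBS in MeCN should then brominate ring B at C5' (ortho to the C4' methoxy group, para to the ether oxygen, meta to the formyl group) to give methyl 2,5-dibromo-3-(4-bromo-6-formyl-2,3-dimethoxyphenoxy)-4-methoxybenzoate F2. BBr3 in CH2Cl2 should cleave the three methyl ethers to methyl 2,5-dibromo-3-(4-bromo-6-formyl-2,3-dihydroxyphenoxy)-4-hydroxybenzoate F3, and excess i-Bu2AlH should reduce formyl and ester groups together to 18.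

Step 7. Addition of the hindered phenoxide (flanked by bromine and methoxy) to the β-carbon may be slow enough that base-induced self-condensation of the bromo enone takes over. The fallback reverses the order of etherification and methylation; it sets out from 5 and 7 and comes back at 9. With one equivalent of KHCO3 in acetone only the more acidic phenol should be ionised, and it should alkylate 7 through its α-bromo ketone tautomer (Williamson-type displacement at sp3 carbon); the resulting aryloxy dione should enolise to methyl 2,5-dibromo-3-[(2-hydroxy-3-oxocyclohex-1-en-1-yl)oxy]-4-methoxybenzoate F4. O-Methylation with Me2SO4 and K2CO3 in acetone should then give 9.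

Step 13. Reduction of esters that sit para to aluminium phenoxides may stall, and the p-hydroxybenzylic oxygens may be lost through quinone methide formation during work-up. The fallback reduces before it demethylates; it sets out from 16 and comes back at 18. i-Bu2AlH in THF should reduce both esters while only one phenol is free, giving 6-bromo-3-[2,5-dibromo-3-(hydroxymethyl)-6-methoxyphenoxy]-4-(hydroxymethyl)-2-methoxyphenol F5. BBr3 in CH2Cl2 should then cleave both methyl ethers and convert both benzylic alcohols into bromides, giving 6-bromo-4-(bromomethyl)-3-[2,5-dibromo-3-(bromomethyl)-6-hydroxyphenoxy]benzene-1,2-diol F6. Brief solvolysis in aqueous acetone with NaHCO3 should give 18, since benzylic bromides para to a free phenol hydrolyse readily.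

Further compounds
F1 | step 9 | methyl 2,5-dibromo-3-(6-formyl-2,3-dimethoxyphenoxy)-4-methoxybenzoate | COC(=O)c1cc(Br)c(OC)c(Oc2c(C=O)ccc(OC)c2OC)c1Br
F2 | step 9 | methyl 2,5-dibromo-3-(4-bromo-6-formyl-2,3-dimethoxyphenoxy)-4-methoxybenzoate | COC(=O)c1cc(Br)c(OC)c(Oc2c(C=O)cc(Br)c(OC)c2OC)c1Br
F3 | step 9 | methyl 2,5-dibromo-3-(4-bromo-6-formyl-2,3-dihydroxyphenoxy)-4-hydroxybenzoate | COC(=O)c1cc(Br)c(O)c(Oc2c(C=O)cc(Br)c(O)c2O)c1Br
F4 | step 7 | methyl 2,5-dibromo-3-[(2-hydroxy-3-oxocyclohex-1-en-1-yl)oxy]-4-methoxybenzoate | COC(=O)c1cc(Br)c(OC)c(OC2=C(O)C(=O)CCC2)c1Br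
F5 | step 13 | 6-bromo-3-[2,5-dibromo-3-(hydroxymethyl)-6-methoxyphenoxy]-4-(hydroxymethyl)-2-methoxyphenol | OCc1cc(Br)c(O)c(OC)c1Oc1c(Br)c(CO)cc(Br)c1OC
F6 | step 13 | 6-bromo-4-(bromomethyl)-3-[2,5-dibromo-3-(bromomethyl)-6-hydroxyphenoxy]benzene-1,2-diol | BrCc1cc(Br)c(O)c(O)c1Oc1c(Br)c(CBr)cc(Br)c1O
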